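Everything rests on cutting the C4′–C5′ bond of the unbranched side chain (C1′ on quinone ring carbon C6, Z-alkene at C10′=C11′). Both atoms are unactivated CH2 groups of the C1′–C9′ polymethylene tether, four carbons from the ring and five from the alkene, so they are united as two electrophiles. A nickel-catalysed decarboxylative cross-electrophile coupling joins (Z)-dodec-7-enoic acid, activated in the flask as its N-hydroxyphthalimide ester, to a 4-arylbutyl bromide whose ring is the quinone masked as a tetramethoxytoluene. One operation completes the C15 chain and leaves no functional group to erase. CAN oxidation and hydrolysis then unveil the 2,5-dihydroxy-1,4-benzoquinone.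

Key step: step 4

Remark: the target is treated as its 2,5-dihydroxy-1,4-benzoquinone tautomer, and compounds 1, 4, 7, 8 and 11 are taken to be commercial.

Step 1
Reactants: 1 1,2,4,5-tetramethoxybenzene
Product: 3 2,3,5,6-tetramethoxytoluene, via tetramethoxyphenyllithium 2 (not isolated)
Conditions: n-BuLi (1.0 equiv), THF, 0 °C to rt; MeI, 0 °C to rt
Reagents that add atoms: iodomethane, CI
Why: Directed ortho-metalation, in which one equivalent of base should lithiate once the ring C–H flanked by two methoxy groups, and the aryllithium is then methylated by SN2 on iodomethane.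

Step 2
Reactants: 3 2,3,5,6-tetramethoxytoluene; 4 1,4-dibromobutane
Product: 6 1-(4-bromobutyl)-2,3,5,6-tetramethoxy-4-methylbenzene, via tetramethoxytolyllithium 5 (not isolated)
Conditions: n-BuLi (1.1 equiv), TMEDA, THF, 0 °C to rt; slow addition to 4 (5 equiv), THF/DMPU, −78 °C to rt
Reagents that add atoms: none
Why: Directed ortho-metalation of the last ring C–H followed by SN2 alkylation, where inverse addition to a large excess of the dibromide should hold the reaction at monosubstitution and n-BuLi does not deprotonate the ring methyl group.

Step 3
Reactants: 7 (6-carboxyhexyl)triphenylphosphonium bromide; 8 pentanal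
Product: 10 (Z)-dodec-7-enoic acid, via carboxylate ylide 9 (not isolated)
Conditions: NaHMDS (2.1 equiv), THF, 0 °C; 8, −78 °C to rt; 1 M HCl work-up
Reagents that add atoms: none
Why: Wittig olefination with a non-stabilised ylide under lithium-free conditions, where the kinetically favoured cis-oxaphosphetane sets the C7=C8 double bond as Z and the second equivalent of base only holds the acid as its carboxylate.

Step 4
Reactants: 6 1-(4-bromobutyl)-2,3,5,6-tetramethoxy-4-methylbenzene; 10 (Z)-dodec-7-enoic acid (1.5–2 equiv); 11 N-hydroxyphthalimide
Product: 13 1,2,4,5-tetramethoxy-3-methyl-6-[(Z)-pentadec-10-en-1-yl]benzene, via NHP ester 12 (not isolated)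
Conditions: 10, 11, DIC, DMAP (cat.), DMA, rt; then 6, NiBr2·dme (10 mol %), 4,4′,4″-tri-tert-butyl-2,2′:6′,2″-terpyridine (10 mol %), Zn dust (3 equiv), rt
Reagents that add atoms: none
Why: DIC esterifies 10 with 11 to the redox-active ester 12, a low-valent nickel species kept alive by zinc transfers one electron to 12, which loses phthalimide anion and CO2 to release the primary (Z)-undec-6-enyl radical, bromide 6 is activated at nickel to a 4-arylbutylnickel species, and radical capture gives a dialkylnickel(III) that reductively eliminates the C4′–C5′ bond. The reaction type is the known nickel-catalysed decarboxylative cross-electrophile coupling of N-hydroxyphthalimide esters made in the flask with unactivated primary alkyl bromides. No ring is closed and no stereocentre is created, and the Z geometry of C10′=C11′ is carried over unchanged from 10. The step needs cross-coupling over homocoupling, which the different activation modes of ester and bromide and the excess of the one-step acid 10 should secure, and any homocoupling products would differ widely from 13 in polarity. The radical carries its alkene at the 6,7-position, so only slow 6-exo closure and a slow allylic 1,5-hydrogen shift compete with capture by nickel, while the tridentate ligand disfavours β-hydride elimination and hence Ni–H isomerisation of the alkene. The reducing medium leaves the very electron-rich tetramethoxyarene untouched, which an anodic Kolbe coupling would not.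

Step 5
Reactants: 13 1,2,4,5-tetramethoxy-3-methyl-6-[(Z)-pentadec-10-en-1-yl]benzene
Product: 14 2,5-dimethoxy-3-methyl-6-[(Z)-pentadec-10-en-1-yl]-1,4-benzoquinone
Conditions: (NH4)2Ce(NO3)6 (2.5 equiv), MeCN/H2O, 0 °C
Reagents that add atoms: water, O
Why: Cerium(IV) oxidative demethylation of a 1,4-dimethoxyarene (two one-electron oxidations, water attacks the ring carbons and methanol leaves), where both para pairs of methoxy groups lead to the same 2,5-dimethoxyquinone and the isolated alkene is far harder to oxidise than the arene.

Step 6
Reactants: 14 2,5-dimethoxy-3-methyl-6-[(Z)-pentadec-10-en-1-yl]-1,4-benzoquinone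
Product: 16 2,5-dihydroxy-3-methyl-6-[(Z)-pentadec-10-en-1-yl]-1,4-benzoquinone, via disodium quinonediolate 15 (not isolated)
Conditions: 2 M NaOH, EtOH, reflux, Ar; then 2 M HCl, 0 °C
Reagents that add atoms: sodium hydroxide, [Na+].[OH-]
Why: Both methoxy groups are vinylogous methyl esters and are replaced by hydroxide through conjugate addition–elimination (vinylogous saponification), acidification frees the bis-enol, and neither the base nor the dilute acid touches the Z-alkene.

Compound list
1 | 1,2,4,5-tetramethoxybenzene | COc1cc(OC)c(OC)cc1OC | starting material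
2 | 2,3,5,6-tetramethoxyphenyllithium | [Li]c1c(OC)c(OC)cc(OC)c1OC | intermediate
3 | 2,3,5,6-tetramethoxytoluene (1,2,4,5-tetramethoxy-3-methylbenzene) | Cc1c(OC)c(OC)cc(OC)c1OC | intermediate
4 | 1,4-dibromobutane | BrCCCCBr | starting material
5 | 2,3,5,6-tetramethoxy-4-methylphenyllithium | [Li]c1c(OC)c(OC)c(C)c(OC)c1OC | intermediate
6 | 1-(4-bromobutyl)-2,3,5,6-tetramethoxy-4-methylbenzene | Cc1c(OC)c(OC)c(CCCCBr)c(OC)c1OC | intermediate
7 | (6-carboxyhexyl)triphenylphosphonium bromide | OC(=O)CCCCCC[P+](c1ccccc1)(c1ccccc1)c1ccccc1.[Br-] | starting material
8 | pentanal | CCCCC=O | starting material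
9 | sodium 7-(triphenyl-λ5-phosphanylidene)heptanoate (carboxylate ylide) | [Na+].[O-]C(=O)CCCCCC=P(c1ccccc1)(c1ccccc1)c1ccccc1 | intermediate
10 | (Z)-dodec-7-enoic acid | CCCC/C=C\CCCCCC(=O)O | intermediate
11 | N-hydroxyphthalimide | ON1C(=O)c2ccccc2C1=O | starting material
12 | 1,3-dioxoisoindolin-2-yl (Z)-dodec-7-enoate (NHP ester) | CCCC/C=C\CCCCCC(=O)ON1C(=O)c2ccccc2C1=O | intermediate
13 | 1,2,4,5-tetramethoxy-3-methyl-6-[(Z)-pentadec-10-en-1-yl]benzene | CCCC/C=C\CCCCCCCCCc1c(OC)c(OC)c(C)c(OC)c1OC | intermediate
14 | 2,5-dimethoxy-3-methyl-6-[(Z)-pentadec-10-en-1-yl]-1,4-benzoquinone | CCCC/C=C\CCCCCCCCCC1=C(OC)C(=O)C(C)=C(OC)C1=O | intermediate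
15 | disodium salt of 16 (quinonediolate) | CCCC/C=C\CCCCCCCCCC1=C([O-])C(=O)C(C)=C([O-])C1=O.[Na+].[Na+] | intermediate
16 | 2,5-dihydroxy-3-methyl-6-[(Z)-pentadec-10-en-1-yl]-1,4-benzoquinone | CCCC/C=C\CCCCCCCCCC1=C(O)C(=O)C(C)=C(O)C1=O | target

Total step count: 6. Longest linear sequence: 5 (steps 1, 2, 4, 5, 6).

Steps most likely to fail

Step 4. Several processes could erode the coupling:
- near-statistical homocoupling of both partners;
- premature reduction of the radical or of the alkylnickel species;
- the allylic 1,5-hydrogen shift or 6-exo closure of the radical;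
- Z/E drift through Ni–H.

The fallback gives the two carbons opposite polarity in a decarboxylative Negishi alkyl–alkyl coupling. It sets out from 6, which Mg turnings in THF should convert into [4-(2,3,5,6-tetramethoxy-4-methylphenyl)butyl]magnesium bromide F1. ZnCl2 (0.5 equiv) then gives bis[4-(2,3,5,6-tetramethoxy-4-methylphenyl)butyl]zinc F2. F2 is coupled with ester 12, this time made from 10 and 11 with DIC and isolated, under NiCl2·glyme/4,4′-di-tert-butyl-2,2′-bipyridine in THF/DMF at rt. The fallback comes back to the route at 13.

Step 2. The hindered aryllithium may substitute sluggishly, the dibromide may undergo E2 elimination, and a second arylation may occur at the far bromide. The fallback uses the arene as a π-nucleophile instead of a carbanion. It sets out from 3, and Friedel–Crafts acylation with 4-bromobutanoyl chloride (O=C(Cl)CCCBr; SnCl4, CH2Cl2, −20 °C) at the only free ring position should give 4-bromo-1-(2,3,5,6-tetramethoxy-4-methylphenyl)butan-1-one F3. Ionic hydrogenation of the electron-rich aryl ketone (Et3SiH, TFA, rt) takes the carbonyl to CH2. The fallback comes back to the route at 6.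

Step 6. The second substitution may stall once the first enolate deactivates the ring, and the alkylquinone may decompose in hot alkali through tautomerisation to quinone methides. The fallback inverts the order of deprotection and oxidation and never passes through a methoxyquinone. It sets out from 13, where B-iodo-9-BBN (4.5 equiv, hexane/CH2Cl2, rt) cleaves aryl methyl ethers without attacking isolated alkenes. After hydrolytic work-up this should give 3-methyl-6-[(Z)-pentadec-10-en-1-yl]benzene-1,2,4,5-tetrol F4. Stirring F4 in EtOAc over aqueous NaHCO3 under air should autoxidise it, and acidification then brings the fallback back to the route at 16.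

Further compounds
F1 | step 4 | [4-(2,3,5,6-tetramethoxy-4-methylphenyl)butyl]magnesium bromide | Cc1c(OC)c(OC)c(CCCC[Mg]Br)c(OC)c1OC
F2 | step 4 | bis[4-(2,3,5,6-tetramethoxy-4-methylphenyl)butyl]zinc | Cc1c(OC)c(OC)c(CCCC[Zn]CCCCc2c(OC)c(OC)c(C)c(OC)c2OC)c(OC)c1OC
F3 | step 2 | 4-bromo-1-(2,3,5,6-tetramethoxy-4-methylphenyl)butan-1-one | Cc1c(OC)c(OC)c(C(=O)CCCBr)c(OC)c1OC
F4 | step 6 | 3-methyl-6-[(Z)-pentadec-10-en-1-yl]benzene-1,2,4,5-tetrol | CCCC/C=C\CCCCCCCCCc1c(O)c(O)c(C)c(O)c1O
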